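**Retrosynthetic overview**
1. Last disconnection, at the C1–O ester bond plus a carboxyl that is lost. Phenethyl icosanoate ⇒ 5-octadecyl Meldrum's acid + 2-phenylethanol (ring opening, loss of acetone and CO2).
2. Key disconnection, at C2–C3 of the acyl chain (numbered from the ester carbonyl C1). 5-Octadecyl Meldrum's acid ⇒ octadecanal + Meldrum's acid + Hantzsch ester in one flask. This three-component reductive alkylation copies one elongation cycle of fatty acid biosynthesis: a C18 acyl unit plus a malonyl C2 unit, dehydration, NAD(P)H-type hydride transfer, and CO2 lost afterwards.
3. Enabling feature: C2 is a CH2 directly on the ester carbonyl C1, so it can be carried as the doubly activated C5 of a malonate whose second carboxyl leaves as CO2. Its neighbour C3 is an unbranched CH2 without a stereocentre, so it can be carried as the aldehyde carbon of a plain C18 chain.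
4. Rings: none is formed. The phenyl ring comes with 2-phenylethanol. The 1,3-dioxane-4,6-dione ring is bought, serves as a temporary activating ring at C1/C2, and is opened in the last step.
5. Octadecanal ⇒ 1-octadecanol (oxidation, made fresh).

Key step: step 2

Remark: the target has no stereocentre, so no stereocontrol is needed. Octadecanal is prepared fresh because stored long-chain aldehyde tends to oxidise and trimerise.

**Step 1**
Reactants: 1 1-octadecanol
Product: 2 octadecanal
Conditions: TEMPO (10 mol%), PhI(OAc)2 (1.1 equiv), CH2Cl2, rt
Reagents that add atoms: none
Why: In this TEMPO/PhI(OAc)2 oxoammonium oxidation the primary alcohol is oxidised by the oxoammonium salt, and without water no aldehyde hydrate is available for further oxidation, so the reaction should stop at the aldehyde; no stereocentre is involved.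

**Step 2**
Reactants: 2 octadecanal; 3 Meldrum's acid (2,2-dimethyl-1,3-dioxane-4,6-dione); 4 Hantzsch ester (diethyl 2,6-dimethyl-1,4-dihydropyridine-3,5-dicarboxylate)
Product: 6 octadecyl Meldrum's acid (5-octadecyl-2,2-dimethyl-1,3-dioxane-4,6-dione), via octadecylidene Meldrum's acid 5 (not isolated)
Conditions: L-proline (10 mol%), CH2Cl2–EtOH (4:1), 25 °C
Reagents that add atoms: none
Why: Proline activates octadecanal 2 as its iminium ion, the enol of Meldrum's acid 3 (C5–H, pKa about 5) adds to it and loss of proline gives the alkylidene 5, which forms the C2–C3 bond of the target as a C=C bond (Knoevenagel condensation); 5, locked by the 1,3-dioxane-4,6-dione ring and therefore strongly electrophilic, then takes a hydride from C4 of Hantzsch ester 4 at the former aldehyde carbon and a proton at C5, which gives 6 and the aromatised pyridine. The closest known reaction type is the amino-acid-catalysed three-component reductive alkylation of cyclic CH-acids with aldehydes and Hantzsch ester (Knoevenagel condensation/transfer hydrogenation cascade), which is established for linear aliphatic aldehydes and Meldrum's acid. The flask copies one elongation cycle of fatty acid biosynthesis: 3 stands for the malonyl unit, 2 for the stearoyl unit one oxidation level lower, so that no ketoreduction is needed and dehydration is spontaneous, and 4 stands for NAD(P)H in the enoyl reduction. No ring is closed and no stereocentre is created, since C5 of 6 carries two identical acyl arms. The step needs monoalkylation and chemoselective hydride transfer: 6 keeps only one C5–H and cannot condense a second time, 4 does not reduce the free aldehyde under these conditions, and the fast irreversible hydride transfer should drain 5 before a second molecule of 3 can add to it in a Michael reaction. Self-aldol condensation of the enolisable aldehyde should be outrun because 3 is far more acidic and is present in equimolar amount from the start.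

**Step 3**
Reactants: 6 octadecyl Meldrum's acid; 7 2-phenylethanol (2 equiv)
Product: 9 phenethyl icosanoate, via malonic half ester 8 (not isolated)
Conditions: Cu powder (10 mol%), pyridine, reflux (115 °C)
Reagents that add atoms: none
Why: In this decarboxylative alcoholysis of a 5-monosubstituted Meldrum's acid the alcohol opens the electrophilic acylal ring (directly or through the carboxyketene formed by loss of acetone) to half ester 8, which loses CO2 in hot pyridine under copper catalysis (malonic-type decarboxylation), so ester formation and removal of the activating group take place in one flask and the transient stereocentre at C2 of 8 disappears with the CO2.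

**Compound list**
1 | 1-octadecanol | CCCCCCCCCCCCCCCCCCO | starting material
2 | octadecanal | CCCCCCCCCCCCCCCCCC=O | intermediate
3 | Meldrum's acid (2,2-dimethyl-1,3-dioxane-4,6-dione) | CC1(C)OC(=O)CC(=O)O1 | starting material
4 | Hantzsch ester (diethyl 2,6-dimethyl-1,4-dihydropyridine-3,5-dicarboxylate) | CCOC(=O)C1=C(C)NC(C)=C(C(=O)OCC)C1 | starting material
5 | octadecylidene Meldrum's acid (5-octadecylidene-2,2-dimethyl-1,3-dioxane-4,6-dione) | CCCCCCCCCCCCCCCCCC=C1C(=O)OC(C)(C)OC1=O | intermediate
6 | octadecyl Meldrum's acid (5-octadecyl-2,2-dimethyl-1,3-dioxane-4,6-dione) | CCCCCCCCCCCCCCCCCCC1C(=O)OC(C)(C)OC1=O | intermediate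
7 | 2-phenylethanol | OCCc1ccccc1 | starting material
8 | malonic half ester (2-[(2-phenylethoxy)carbonyl]icosanoic acid, racemic) | CCCCCCCCCCCCCCCCCCC(C(=O)O)C(=O)OCCc1ccccc1 | intermediate
9 | phenethyl icosanoate | CCCCCCCCCCCCCCCCCCCC(=O)OCCc1ccccc1 | target

**Total step count:** 3
**Longest linear sequence:** 3 steps (1 → 2 → 6 → 9)

**Steps most likely to fail**

1. **Step 2.** A second molecule of Meldrum's acid may add to the alkylidene in a Michael reaction faster than hydride is transferred. The enolisable aldehyde may self-condense under amine catalysis. The waxy aldehyde may dissolve too poorly for the condensation to keep pace.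
 - The fallback sets out from 2 and comes back at 9, and it forms the same C2–C3 bond with the ester already in place.
 - Meldrum's acid 3 is opened with 2-phenylethanol 7 in refluxing toluene to mono(2-phenylethyl) malonate F1.
 - F1 is condensed with 2 in a decarboxylative Doebner–Knoevenagel reaction (DMAP cat., DMF, or piperidine/pyridine) to 2-phenylethyl (E)-icos-2-enoate F2.
 - Hydrogenation (H2, Pd/C, EtOAc) should give 9. The O–CH2 of the 2-phenylethyl ester is not benzylic and should not be hydrogenolysed. Any β,γ-unsaturated isomer converges on the same product.

2. **Step 3.** Ring opening may be slow because the pyridinium enolate of 6 is a poor electrophile. Decarboxylation of the half ester may stay incomplete. Adventitious water may compete with the alcohol for the ring.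
 - The fallback sets out from 6 and comes back at 9, and it separates removal of the activating group from ester formation.
 - 6 is hydrolysed (aq. NaOH, then HCl) to 2-octadecylmalonic acid F3.
 - F3 is decarboxylated neat at about 160 °C to icosanoic acid F4.
 - F4 is esterified with 7 in a Fischer esterification (TsOH cat., toluene, Dean–Stark) to 9.

3. **Step 1.** Oxidation may run on to the acid. The hemiacetal of product and starting alcohol may be oxidised to the dimeric ester. The aldehyde may trimerise on handling.
 - The fallback sets out from 1 and comes back at 6. It avoids the aldehyde altogether and forms the C2–C3 bond at the acyl oxidation level, as a Claisen-type acylation.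
 - 1 is oxidised completely (TEMPO cat., NaClO2, NaOCl cat., MeCN/phosphate buffer) to octadecanoic acid F5.
 - F5 is coupled with Meldrum's acid 3 (DCC, DMAP, CH2Cl2) to 5-(1-hydroxyoctadecylidene) Meldrum's acid F6.
 - F6 is reduced with NaBH4 in AcOH/CH2Cl2 (reduction, elimination, conjugate reduction) to 6.

**Further compounds**
F1 | step 2 | mono(2-phenylethyl) malonate | OC(=O)CC(=O)OCCc1ccccc1
F2 | step 2 | 2-phenylethyl (E)-icos-2-enoate | CCCCCCCCCCCCCCCCC/C=C/C(=O)OCCc1ccccc1
F3 | step 3 | 2-octadecylmalonic acid | CCCCCCCCCCCCCCCCCCC(C(=O)O)C(=O)O
F4 | step 3 | icosanoic acid | CCCCCCCCCCCCCCCCCCCC(=O)O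
F5 | step 1 | octadecanoic acid | CCCCCCCCCCCCCCCCCC(=O)O
F6 | step 1 | 5-(1-hydroxyoctadecylidene) Meldrum's acid | CCCCCCCCCCCCCCCCCC(O)=C1C(=O)OC(C)(C)OC1=O
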